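## Structural features

The target is a diaryl ester of the depside type. Ring A, a 2-hydroxy-4-methoxy-3,6-dimethylbenzoyl unit, is joined through its carboxyl group and one O–CH2 bridge to C6 of ring B, the benzene ring of a phthalide (numbered C1 carbonyl, O2, C3, C3a, C4–C7, C7a). Ring B is substituted everywhere except C4: methoxy at C5, the acyloxymethyl group at C6, and a phenol at C7 that is hydrogen-bonded to the lactone carbonyl. Ring A likewise carries a phenol chelated to its own ester carbonyl. The only stereocentre is C3, the lactol (hemiacylal) carbon, with R configuration; it has no neighbouring stereocentre, so nothing else in the molecule can relay its configuration. The fragile groups are the lactol, which opens to an achiral 2-formylbenzoic acid in water or with base; the benzylic ester, whose CH2 lies between two oxygen-bearing ring carbons and ionises easily; and the beta-resorcylic-type acid of ring A, which can decarboxylate. The ring A carboxyl is flanked by a hydroxyl and a methyl group, so esterification by activating that carbonyl is poor. The real difficulty is therefore twofold: joining the halves without acyl activation, and oxidising C3 late, selectively and with a configuration that survives. The key step uses the fact that the bridging CH2 stands on C6 of ring B, ortho to the C7 phenol: it is one formaldehyde unit, and the C7–O/C6/CH2 array can pass through an ortho-quinone methide that the ring A acid captures through oxygen.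

## Logic of the disconnections

17 ⇒ 16. The bond cut is the acetyl C–O bond on the C3 oxygen. The free lactol cannot keep its configuration through any further chemistry, so it is held until the end as an acylal. The gain is a configurationally robust precursor. The forward step must cleave only the acyl–oxygen bond, in a neutral anhydrous medium, and leave the aryl ester alone.

16 ⇒ 15. The same O–acyl bond is now treated as the stereo-defining event. Racemic 15 is an acceptable precursor because its enantiomers interconvert through 14. The gain is that no earlier step carries a stereochemical demand. The forward step needs a catalyst that acylates only one lactol enantiomer, spares both phenols, and is slower than the racemisation.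

15 ⇒ 13. The C3–O bond is cut back to a C–H bond. This removes the only stereocentre and the most fragile group and arrives at the product of the union. The forward step must oxidise C3–H in the presence of two aryl methyl groups, two methoxy groups and a second benzylic O–CH2; only an enzyme can be expected to do this. A single enantioselective hydroxylation would be two steps shorter, but it was set aside: in aqueous buffer the lactol opens to 14 and any configuration is lost.

13 ⇒ 6 + 10 + 9. The C6–CH2 bond and the CH2–O bond are cut. This leaves the hindered acyl C–O bond of ring A intact and uses the C7 phenol as the handle. The gain is two aromatic pieces of similar size and a one-carbon unit. The forward step must place the carbon of 10 at C6 and not C4, and the electrophile so formed must be taken by the carboxyl oxygen of 9 and not by an aromatic carbon.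

6 ⇒ 5. The C7 O–H is traced back to an O–CH3, because a free phenol next to the carbonyl would interfere with the organolithium chemistry that builds the lactone. The gain is a symmetrical dimethoxy pattern. The forward demethylation must distinguish the C7 from the C5 methoxy group.

5 ⇒ 2. The C7a–C1 bond and the lactone O2–C1 bond are cut; the carbonyl carbon becomes a one-carbon electrophile and the ring oxygen is the benzylic hydroxyl. The gain is a simple bromobenzyl alcohol. The forward step needs an aryl anion at the carbon between the methoxy and hydroxymethyl groups.

2 ⇒ 1. The C–Br bond is cut. The forward bromination must go to C2 and not to C4 between the two methoxy groups.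

9 ⇒ 8 ⇒ 7. The ester O–CH3 and then the C4 ether O–CH3 are cut, which leads to commercial 7. The forward steps must methylate the C4 phenol and not the chelated C2 phenol, and must hydrolyse a di-ortho-substituted ester without decarboxylation.

## Other disconnections considered

Alternative 1: The cut runs through ring B at C3a–C4 and C7–C7a, so that the benzene ring is annulated onto a preformed, enantiopure five-membered lactone. In the forward sense the ketene acetal diene A3 would add to bromobutenolide A2 in a Diels–Alder reaction, the unsubstituted diene terminus bonding to the beta carbon of the butenolide. Loss of HBr and of methoxytrimethylsilane would aromatise the adduct to A1.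
- In favour: A1 already holds C3 at the lactol oxidation level as a configurationally stable (R)-acetate, together with the C5 methoxy, C6 oxymethyl and C7 hydroxy groups. No C–H oxidation of a finished ester is needed; on this point it is the better plan.
- Against: A3 is a hydrolytically sensitive, fully substituted ketene acetal that needs several steps. The dehydrobromination gives a butenolide whose C3 hydrogen is gamma to the carbonyl and acidic, so the base that removes HBr could erase the stereocentre through an isobenzofuranolate. After A1 the silyl ether must still be cleaved, the benzylic alcohol esterified with 9 by oxygen alkylation, and the acetate removed.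
- Comparison: in structure both plans map cleanly onto ring B, and the alternative covers C3 as well. In mechanism the chosen union is stereochemically innocent, whereas the alternative carries a base-sensitive centre through an elimination and an aromatisation. In step economy the alternative is expected to be longer (two fragments of about three to four steps each, then four more) against nine steps. Its final unmasking is the same operation as step 9, so the two are equal there.

Alternative 2: The cut removes three bonds of ring B (C4–C5, C6–C7, C3a–C7a), so that the arene arises from three alkynes held together by a propargyl ester and a silyl ether. In the forward sense triyne A5 would be cyclotrimerised by RhCl(PPh3)3 (monovalent rhodium) to A4, closing ring B, the lactone and a five-membered oxasilole at once. Tamao–Fleming oxidation of the C7–Si bond with cleavage of the Si–O bond would then release the C7 phenol and the C6 hydroxymethyl group, that is F1.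
- In favour: the tethers leave no regiochemical choice, a certainty equal to that of the boron template. The key step is an established reaction type and is the better-precedented of the two. No ortho-quinone methide and no selective demethylation are involved.
- Against: A5 contains an ynol ether and a silylated propiolate, both fragile, and needs about six steps. Oxidising a hindered aryl–Si(iPr)2 unit calls for fluoride and basic peroxide, which a phthalide tolerates poorly. The sequence ends at F1, so the ester bond and the whole C3 problem remain.
- Comparison: in structure it solves only the substitution pattern of ring B, which the chosen plan takes from a commercial arene in three steps. In mechanism it is the safer key step. In step economy it is clearly longer, roughly twice the length before the ester is formed.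

Alternative 3: The cut removes the ring oxygen, that is the C1–O2 and O2–C3 bonds, and leads back to a benzocyclobutenone. In the forward sense the silyl-protected alpha-hydroxy ketone A7 would undergo Baeyer–Villiger oxidation with buffered H2O2. The oxygen-bearing carbon should migrate in preference to the aryl carbon and with retention, expanding the four-membered ketone to the five-membered lactone A6; fluoride would then remove both silyl groups.
- In favour: the stereocentre is made as an ordinary protected secondary alcohol on a carbocycle, where ring–chain tautomerism is impossible. It is transferred stereospecifically and unmasked from a silyl acetal under non-basic conditions. On the handling of C3 it is better than the chosen plan, which needs three enzymatic steps. (By the CIP rules A6 and A7 are S because silicon outranks carbon; the spatial arrangement is that of the target.)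
- Against: A7, an enantiopure pentasubstituted benzocyclobutenone already carrying the ring A ester, is harder to reach than any compound of the chosen route. It needs a regiocontrolled [2+2] of a tetrasubstituted aryne, asymmetric introduction of the oxygen, and a strained ring that opens with nucleophiles or heat. Aryl migration would give a benzofuranone, and the peroxide must spare electron-rich ring A.
- Comparison: in structure it addresses the stereochemical difficulty directly, while the chosen plan addresses the ester bond directly. In mechanism its key step is the more reliable. In step economy it is expected to need well over a dozen steps, most before the key step, against nine.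

Key step: step 6

Remark on the chemistry (assumption): the C3 lactol equilibrates with an achiral ring-opened formylbenzoic acid in water and with base, so the route assumes the single enantiomer can only be delivered by fixing C3 as an acylal and unmasking it last under neutral anhydrous conditions, with the product kept cold and dry.

## Route

Step 1
Reactants: 1 3,5-dimethoxybenzyl alcohol
Product: 2 2-bromo-3,5-dimethoxybenzyl alcohol
Conditions: NBS (1.0 equiv), CH2Cl2, 0 °C to rt
Reagents that add atoms: N-bromosuccinimide, O=C1CCC(=O)N1Br
Why: Electrophilic aromatic bromination; C2 is para to one methoxy group and ortho to the other and is less crowded than C4 between both methoxy groups, so one equivalent of NBS in the cold should give the 2-bromide.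

Step 2
Reactants: 2 2-bromo-3,5-dimethoxybenzyl alcohol
Product: 5 5,7-dimethoxyphthalide, via aryllithium alkoxide 3 (not isolated), via hydroxy acid 4 (not isolated)
Conditions: n-BuLi (2.2 equiv), THF, −78 °C; CO2, −78 °C to rt; 2 M HCl, rt
Reagents that add atoms: carbon dioxide, O=C=O
Why: The first equivalent of n-BuLi deprotonates the alcohol and the second performs bromine–lithium exchange to the chelated aryllithium 3, which is carboxylated by CO2; acidification frees hydroxy acid 4, which lactonises at once to the five-membered lactone.

Step 3
Reactants: 5 5,7-dimethoxyphthalide
Product: 6 7-hydroxy-5-methoxyphthalide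
Conditions: BCl3 (1.2 equiv), CH2Cl2, −78 to 0 °C; H2O
Reagents that add atoms: none
Why: Chelation-controlled Lewis-acid demethylation; boron bridges the lactone carbonyl oxygen and the neighbouring C7 methoxy oxygen in a six-membered chelate and chloride removes that methyl group by SN2, whereas the C5 methoxy group has no carbonyl next to it and should stay.

Step 4
Reactants: 7 methyl 2,4-dihydroxy-3,6-dimethylbenzoate (atraric acid)
Product: 8 methyl 2-hydroxy-4-methoxy-3,6-dimethylbenzoate
Conditions: MeI (1.1 equiv), K2CO3 (1.1 equiv), acetone, reflux
Reagents that add atoms: iodomethane, CI
Why: Williamson ether synthesis; the C2 phenol is tied up in a hydrogen bond to the ester carbonyl and is the weaker nucleophile, so a slight excess of MeI with a mild base should methylate only the C4 phenol.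

Step 5
Reactants: 8 methyl 2-hydroxy-4-methoxy-3,6-dimethylbenzoate
Product: 9 2-hydroxy-4-methoxy-3,6-dimethylbenzoic acid
Conditions: KOH (6 equiv), DMSO/H2O 4:1, 90 °C; then 1 M HCl, 0 °C, pH 2
Reagents that add atoms: KOH, [K+].[OH-]
Why: Saponification of a di-ortho-substituted ester that is further deactivated as its phenoxide, hence hot aqueous DMSO; acidification in the cold keeps the acid from decarboxylating.

Step 6
Reactants: 6 7-hydroxy-5-methoxyphthalide; 10 formaldehyde (used as paraformaldehyde); 9 2-hydroxy-4-methoxy-3,6-dimethylbenzoic acid
Product: 13 (7-hydroxy-5-methoxy-1-oxo-1,3-dihydro-2-benzofuran-6-yl)methyl 2-hydroxy-4-methoxy-3,6-dimethylbenzoate, via cyclic phenylboronate 11 (not isolated), via ortho-quinone methide 12 (not isolated)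
Conditions: PhB(OH)2 (1.1 equiv), (CH2O)n (3 equiv), EtCO2H (0.2 equiv), PhMe, reflux, Dean–Stark; evaporate; then 9 (2.2 equiv), PhMe, 4 Å MS, 100 °C; aq. NaHCO3 work-up
Reagents that add atoms: none
Why: Proposed new method: PhB(OH)2 esterifies the C7 phenol of 6 and the aryl borate delivers formaldehyde through a six-membered transition state to C6, the only free carbon ortho to that oxygen, after which B–O condensation closes the temporary six-membered dioxaborin of 11 while water is removed azeotropically. After excess formaldehyde and the propionic acid have been evaporated, acid 9 protonates the benzylic B–O oxygen of 11 and the C–O bond ionises, assisted by the C7 oxygen and the C5 methoxy group, to the boron-bound ortho-quinone methide 12, whose exocyclic CH2 takes up the carboxylate oxygen of 9 in a 1,4-addition that makes ring B aromatic again. The closest known reaction types are the phenylboronic acid-templated ortho-hydroxymethylation of phenols to 2-phenyl-4H-1,3,2-benzodioxaborins, the thermal or acid-induced opening of such dioxaborins to ortho-quinone methides, and the conjugate addition of carboxylic acids to ortho-quinone methides; their union in one flask with a hindered salicylic acid as nucleophile has not been shown. No ring of 13 is formed (the dioxaborin is closed by condensation and opened again within the step) and no stereocentre is created. Ortho over para selectivity (C6, not C4) is secured by the boron tether on the C7 oxygen. Capture at oxygen and not at carbon is expected on kinetic grounds: the carboxylate is the best nucleophile present, C5 of ring A is deactivated by conjugation of its oxygen substituents with the carboxyl group, and ring A cannot be hydroxymethylated because formaldehyde is gone before 9 enters and both carbons ortho to its phenol are substituted. The hindered carbonyl of 9 is never activated, so its two ortho substituents do not matter, and the second equivalent of 9 binds the released PhB(OH) unit as a six-membered salicylate chelate, which should pull the opening of 11 forward.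

Step 7
Reactants: 13 (7-hydroxy-5-methoxy-1-oxo-1,3-dihydro-2-benzofuran-6-yl)methyl 2-hydroxy-4-methoxy-3,6-dimethylbenzoate
Product: 15 rac-(3,7-dihydroxy-5-methoxy-1-oxo-1,3-dihydro-2-benzofuran-6-yl)methyl 2-hydroxy-4-methoxy-3,6-dimethylbenzoate, via ring-opened formylbenzoic acid 14 (not isolated)
Conditions: cytochrome P450 BM3 (CYP102A1) variant chosen from a panel for C3 hydroxylation, NADP+ (cat.), glucose dehydrogenase, D-glucose, air, KH2PO4/K2HPO4 buffer pH 8, DMSO (5% v/v), 25 °C; then 1 M HCl to pH 2, 0 °C, EtOAc
Reagents that add atoms: dioxygen, O=O
Why: Cytochrome P450 benzylic hydroxylation (hydrogen abstraction by the heme iron–oxo species, then oxygen rebound) at the C3–H bonds, which are both benzylic and alpha to the lactone oxygen and are the most exposed of the activated C–H bonds; the lactol ionises in the buffer to the ring-opened carboxylate of 14, which leaves the active site and should escape further oxidation, and closes again on acidification. No stereochemical demand is made here because 14 is achiral.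

Step 8
Reactants: 15 rac-(3,7-dihydroxy-5-methoxy-1-oxo-1,3-dihydro-2-benzofuran-6-yl)methyl 2-hydroxy-4-methoxy-3,6-dimethylbenzoate
Product: 16 [(3R)-3-acetoxy-7-hydroxy-5-methoxy-1-oxo-1,3-dihydro-2-benzofuran-6-yl]methyl 2-hydroxy-4-methoxy-3,6-dimethylbenzoate
Conditions: immobilised lipase (Burkholderia cepacia lipase or Candida antarctica lipase B, chosen by screening for the (R)-acetate), vinyl acetate (3 equiv), Et3N (0.1 equiv), MTBE, 30 °C
Reagents that add atoms: vinyl acetate, CC(=O)OC=C
Why: Lipase-catalysed acylative dynamic kinetic resolution, the reaction type known for 5-hydroxy-2(5H)-furanones and related cyclic hemiacylals; the lactol enantiomers interconvert through ring-opened 14 under amine catalysis while the acyl-enzyme acetylates only the (R)-lactol, so the chiral active site sets C3 and the acylal formed can no longer ring-open. The two phenols, hindered and hydrogen-bonded to carbonyl groups, are not expected to be lipase substrates.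

Step 9
Reactants: 16 [(3R)-3-acetoxy-7-hydroxy-5-methoxy-1-oxo-1,3-dihydro-2-benzofuran-6-yl]methyl 2-hydroxy-4-methoxy-3,6-dimethylbenzoate
Product: 17 [(3R)-3,7-dihydroxy-5-methoxy-1-oxo-1,3-dihydro-2-benzofuran-6-yl]methyl 2-hydroxy-4-methoxy-3,6-dimethylbenzoate (target)
Conditions: the lipase of step 8, n-BuOH (5 equiv), dry MTBE, 20 °C; filter; evaporate below 25 °C; no aqueous work-up
Reagents that add atoms: none
Why: Lipase-catalysed alcoholysis (transesterification); the enzyme that formed the (R)-acetate must by microscopic reversibility accept it as acyl donor, cleavage is at the acyl–oxygen bond so the C3–O bond and the R configuration are untouched, and the neutral anhydrous medium lacks the water and base that open the lactol. The hindered benzoate ester is not a lipase substrate.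

## Compound list

1 | 3,5-dimethoxybenzyl alcohol | COc1cc(CO)cc(OC)c1 | starting material
2 | 2-bromo-3,5-dimethoxybenzyl alcohol | COc1cc(CO)c(Br)c(OC)c1 | intermediate
3 | lithium (2-lithio-3,5-dimethoxyphenyl)methanolate, the dilithiated form of 2 (not isolated) | [Li]OCc1cc(OC)cc(OC)c1[Li] | intermediate
4 | 2-(hydroxymethyl)-4,6-dimethoxybenzoic acid, formed as its dilithium salt and freed on acidification (not isolated) | COc1cc(CO)c(C(=O)O)c(OC)c1 | intermediate
5 | 5,7-dimethoxyphthalide (5,7-dimethoxy-2-benzofuran-1(3H)-one) | COc1cc(OC)c2C(=O)OCc2c1 | intermediate
6 | 7-hydroxy-5-methoxyphthalide | COc1cc(O)c2C(=O)OCc2c1 | intermediate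
7 | methyl 2,4-dihydroxy-3,6-dimethylbenzoate (atraric acid) | COC(=O)c1c(C)cc(O)c(C)c1O | starting material
8 | methyl 2-hydroxy-4-methoxy-3,6-dimethylbenzoate | COC(=O)c1c(C)cc(OC)c(C)c1O | intermediate
9 | 2-hydroxy-4-methoxy-3,6-dimethylbenzoic acid | COc1cc(C)c(C(=O)O)c(O)c1C | intermediate
10 | formaldehyde (used as paraformaldehyde) | C=O | starting material
11 | cyclic phenylboronate of 7-hydroxy-6-(hydroxymethyl)-5-methoxyphthalide (2-phenyl-4H-1,3,2-dioxaborin fused at C6–C7; not isolated) | COc1cc2COC(=O)c2c2OB(c3ccccc3)OCc12 | intermediate
12 | 5-methoxy-6-methylidene-2-benzofuran-1,7(3H,6H)-dione, the ortho-quinone methide of ring B, formed boron-bound (not isolated) | C=C1C(=O)C2=C(COC2=O)C=C1OC | intermediate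
13 | (7-hydroxy-5-methoxy-1-oxo-1,3-dihydro-2-benzofuran-6-yl)methyl 2-hydroxy-4-methoxy-3,6-dimethylbenzoate (3-deoxy target) | COc1cc(C)c(C(=O)OCc2c(OC)cc3c(c2O)C(=O)OC3)c(O)c1C | intermediate
14 | 2-formyl-6-hydroxy-4-methoxy-5-{[(2-hydroxy-4-methoxy-3,6-dimethylbenzoyl)oxy]methyl}benzoic acid, ring-opened form of 15, present as carboxylate in the buffer (not isolated) | COc1cc(C)c(C(=O)OCc2c(OC)cc(C=O)c(C(=O)O)c2O)c(O)c1C | intermediate
15 | rac-(3,7-dihydroxy-5-methoxy-1-oxo-1,3-dihydro-2-benzofuran-6-yl)methyl 2-hydroxy-4-methoxy-3,6-dimethylbenzoate (racemic lactol) | COc1cc(C)c(C(=O)OCc2c(OC)cc3c(c2O)C(=O)OC3O)c(O)c1C | intermediate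
16 | [(3R)-3-acetoxy-7-hydroxy-5-methoxy-1-oxo-1,3-dihydro-2-benzofuran-6-yl]methyl 2-hydroxy-4-methoxy-3,6-dimethylbenzoate | COc1cc(C)c(C(=O)OCc2c(OC)cc3c(c2O)C(=O)O[C@H]3OC(C)=O)c(O)c1C | intermediate
17 | [(3R)-3,7-dihydroxy-5-methoxy-1-oxo-1,3-dihydro-2-benzofuran-6-yl]methyl 2-hydroxy-4-methoxy-3,6-dimethylbenzoate | COc1cc(C)c(C(=O)OCc2c(OC)cc3c(c2O)C(=O)O[C@H]3O)c(O)c1C | target

## Step count and least certain steps

Total step count: 9. Longest linear sequence: 7 steps (steps 1, 2, 3, 6, 7, 8, 9); the acid branch (steps 4, 5) joins at step 6.

Step 6 (key step, proposed new method). The most likely failures are incomplete opening of the stable six-membered boronate, and reversible ionisation of the benzylic ester that lets the ortho-quinone methide drain into irreversible carbon-benzylation (at C4 of a second phenol unit or C5 of ring A) and oligomerisation. Slow thermal decarboxylation of 9 is a further risk. The fallback uses known chemistry and sets out from 6. Boronate 11 is formed as in the first stage and cleaved in the same flask by transesterification with propane-1,3-diol to 7-hydroxy-6-(hydroxymethyl)-5-methoxyphthalide F1. The primary benzylic alcohol of F1 is then esterified with 9 under Mitsunobu conditions (PPh3, DIAD, THF, 0 °C). The carboxylic acid is the most acidic pronucleophile and again reacts through oxygen, so its hindrance is irrelevant. The fallback comes back to the route at 13.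

Step 7. The most likely failure is oxidation at the wrong site: the aryl methyl groups of ring A, O-demethylation, or the C6–CH2–O methylene, whose hydroxylation would cleave the ester. The bulky substrate may also not be accepted. The fallback introduces the C3 oxygen chemically at the stage of 5, where the C3 hydrogens are the only benzylic ones. Radical bromination (NBS, AIBN, PhCF3, reflux) should give 3-bromo-5,7-dimethoxyphthalide F2, and hydrolysis (H2O/THF, reflux) 3-hydroxy-5,7-dimethoxyphthalide F3. BCl3 as in step 3 should give 3,7-dihydroxy-5-methoxyphthalide F4, and the lipase resolution of step 8 (R)-3-acetoxy-7-hydroxy-5-methoxyphthalide F5. Phenylboronic acid-templated hydroxymethylation then gives the cyclic phenylboronate F6, which propane-1,3-diol cleaves to (R)-3-acetoxy-7-hydroxy-6-(hydroxymethyl)-5-methoxyphthalide F7. Mitsunobu esterification of F7 with 9 comes back to the route at 16. Only a spectator group at C3 of the phenol partner changes; the bonds formed in the union are the same.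

Step 8. The most likely failure is a plain kinetic resolution (ring opening through 14 slower than acylation), weak discrimination, or the opposite enantiopreference of the available lipases. The fallback sets out from 15 and replaces the enzyme by a chiral Lewis-base (isothiourea) acyl-transfer catalyst, available as either enantiomer, with isobutyric anhydride and iPr2NEt in CH2Cl2. This is acylative dynamic kinetic resolution of a kind established for cyclic lactols, and should give [(3R)-7-hydroxy-3-(isobutyryloxy)-5-methoxy-1-oxo-1,3-dihydro-2-benzofuran-6-yl]methyl 2-hydroxy-4-methoxy-3,6-dimethylbenzoate F8. Alcoholysis as in step 9 then comes back to the route at 17.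

Step 9. The most likely failure is erosion of configuration by ring–chain tautomerism of the freed lactol during a slow alcoholysis, or a conversion that stalls at equilibrium. The fallback sets out from 15 and changes the unmasking chemistry. Vinyl chloroacetate is used in the lipase resolution to give [(3S)-3-(chloroacetoxy)-7-hydroxy-5-methoxy-1-oxo-1,3-dihydro-2-benzofuran-6-yl]methyl 2-hydroxy-4-methoxy-3,6-dimethylbenzoate F9 (S only by the CIP rules; same spatial arrangement as 16). The chloroacetyl group is then removed with thiourea (THF/EtOH, rt): sulfur alkylation and cyclisation to 2-imino-1,3-thiazolidin-4-one release the lactol oxygen with the C3–O bond intact under slightly acidic conditions. The fallback comes back to the route at 17.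

Step 5. The most likely failure is incomplete hydrolysis of the hindered, phenoxide-deactivated ester, or decarboxylation on acidification. The fallback sets out from 8 and cleaves the O–CH3 bond instead of the acyl–oxygen bond: LiI in refluxing EtOAc (SN2 at the methyl group) gives the lithium carboxylate, and cold dilute HCl comes back to the route at 9.

## Further compounds

F1 | step 6 | 7-hydroxy-6-(hydroxymethyl)-5-methoxyphthalide | COc1cc2COC(=O)c2c(O)c1CO
F2 | step 7 | 3-bromo-5,7-dimethoxyphthalide (racemic) | COc1cc(OC)c2C(=O)OC(Br)c2c1
F3 | step 7 | 3-hydroxy-5,7-dimethoxyphthalide (racemic) | COc1cc(OC)c2C(=O)OC(O)c2c1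
F4 | step 7 | 3,7-dihydroxy-5-methoxyphthalide (racemic) | COc1cc(O)c2C(=O)OC(O)c2c1
F5 | step 7 | (R)-3-acetoxy-7-hydroxy-5-methoxyphthalide | COc1cc2c(c(O)c1)C(=O)O[C@H]2OC(C)=O
F6 | step 7 | cyclic phenylboronate of F7 (2-phenyl-4H-1,3,2-dioxaborin fused at C6–C7 of (R)-3-acetoxy-5-methoxyphthalide) | COc1cc2c(c3OB(c4ccccc4)OCc13)C(=O)O[C@H]2OC(C)=O
F7 | step 7 | (R)-3-acetoxy-7-hydroxy-6-(hydroxymethyl)-5-methoxyphthalide | COc1cc2c(c(O)c1CO)C(=O)O[C@H]2OC(C)=O
F8 | step 8 | [(3R)-7-hydroxy-3-(isobutyryloxy)-5-methoxy-1-oxo-1,3-dihydro-2-benzofuran-6-yl]methyl 2-hydroxy-4-methoxy-3,6-dimethylbenzoate | COc1cc(C)c(C(=O)OCc2c(OC)cc3c(c2O)C(=O)O[C@H]3OC(=O)C(C)C)c(O)c1C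
F9 | step 9 | [(3S)-3-(chloroacetoxy)-7-hydroxy-5-methoxy-1-oxo-1,3-dihydro-2-benzofuran-6-yl]methyl 2-hydroxy-4-methoxy-3,6-dimethylbenzoate | COc1cc(C)c(C(=O)OCc2c(OC)cc3c(c2O)C(=O)O[C@H]3OC(=O)CCl)c(O)c1C
F0 | step 5 | none | none
A1 | alternative 1 | (R)-3-acetoxy-6-[(tert-butyldimethylsilyloxy)methyl]-7-hydroxy-5-methoxyphthalide | COc1cc2c(c(O)c1CO[Si](C)(C)C(C)(C)C)C(=O)O[C@H]2OC(C)=O
A2 | alternative 1 | (R)-5-acetoxy-3-bromofuran-2(5H)-one | O=C1O[C@@H](OC(C)=O)C=C1Br
A3 | alternative 1 | 2-[(tert-butyldimethylsilyloxy)methyl]-1,3-dimethoxy-1-(trimethylsilyloxy)buta-1,3-diene | C=C(OC)C(CO[Si](C)(C)C(C)(C)C)=C(OC)O[Si](C)(C)C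
A4 | alternative 2 | oxasilole-fused 5-methoxyphthalide (diisopropylsilyl bridging C7 and the C6 CH2–O) | COc1cc2COC(=O)c2c2c1CO[Si]2(C(C)C)C(C)C
A5 | alternative 2 | prop-2-yn-1-yl 3-{diisopropyl[(3-methoxyprop-2-yn-1-yl)oxy]silyl}prop-2-ynoate | C#CCOC(=O)C#C[Si](C(C)C)(C(C)C)OCC#COC
A6 | alternative 3 | [(3S)-3,7-bis(tert-butyldimethylsilyloxy)-5-methoxy-1-oxo-1,3-dihydro-2-benzofuran-6-yl]methyl 2-hydroxy-4-methoxy-3,6-dimethylbenzoate (bis-silylated target) | COc1cc(C)c(C(=O)OCc2c(OC)cc3c(c2O[Si](C)(C)C(C)(C)C)C(=O)O[C@H]3O[Si](C)(C)C(C)(C)C)c(O)c1C
A7 | alternative 3 | [(7S)-2,7-bis(tert-butyldimethylsilyloxy)-4-methoxy-8-oxobicyclo[4.2.0]octa-1,3,5-trien-3-yl]methyl 2-hydroxy-4-methoxy-3,6-dimethylbenzoate (2-silyloxybenzocyclobutenone ester) | COc1cc(C)c(C(=O)OCc2c(OC)cc3c(c2O[Si](C)(C)C(C)(C)C)C(=O)[C@H]3O[Si](C)(C)C(C)(C)C)c(O)c1C
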